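**Retrosynthetic overview**
- C40 = C15 + C10 + C15: the C11=C12 and C11′=C12′ bonds are cut (two Wittig olefinations), giving the commercial C10 trienedial, a trihydroxy C15 phosphonium salt and a 3‑hydroxy‑ε C15 phosphonium salt.
- Trihydroxy end: the all‑cis 3,5,6‑triol comes from a hydroxyl‑directed OsO4 [3+2] cycloaddition on (3R)‑3‑hydroxy‑β‑ionone, which is made from (4R,6R)‑actinol by enol triflate formation and Heck coupling; vinyl Grignard addition and PPh3·HBr then give the C15 salt.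
- ε end: (R)‑α‑ionone supplies C6′; HWE homologation, allylic oxidation at C3′ and a trans‑selective bulky‑hydride reduction set C3′.
- Ring order: no carbocycle is built, both six‑membered rings are bought. The only rings formed are transient: the five‑membered osmate ester (trihydroxy ring), then the oxaphosphetanes of the two Wittig steps (ε side first, trihydroxy side last).

Assumption: (4R,6R)‑actinol and (R)‑(+)‑α‑ionone are bought enantiopure and are the only chiral inputs.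

**Step 1**
Reactants: 1 (4R,6R)-4-hydroxy-2,2,6-trimethylcyclohexan-1-one [(−)-actinol]
Product: 2 (4R,6R)-2,2,6-trimethyl-4-[(triethylsilyl)oxy]cyclohexan-1-one
Conditions: Et3SiCl, imidazole, DMF, 0 °C → rt
Reagents that add atoms: chlorotriethylsilane, CC[Si](Cl)(CC)CC
Why: Imidazole‑promoted silyl ether formation masks the only hydroxyl against the strong base of step 2 and touches no stereocentre.

**Step 2**
Reactants: 2 (4R,6R)-2,2,6-trimethyl-4-[(triethylsilyl)oxy]cyclohexan-1-one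
Product: 4 (4R)-2,6,6-trimethyl-4-[(triethylsilyl)oxy]cyclohex-1-en-1-yl trifluoromethanesulfonate, via lithium enolate 3 (not isolated)
Conditions: LiN(i-Pr)2, THF, −78 → 0 °C; then PhNTf2, −78 °C → rt
Reagents that add atoms: N-phenylbis(trifluoromethanesulfonimide), O=S(=O)(N(c1ccccc1)S(=O)(=O)C(F)(F)F)C(F)(F)F; lithium diisopropylamide, [Li+].CC(C)[N-]C(C)C (lithium in 3 only)
Why: Enolate formation and O‑triflation; the ketone can enolise only toward the methine carbon (the other α‑carbon is quaternary), so one enol triflate forms and the bought carbinol centre (future C3) is untouched.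

**Step 3**
Reactants: 4 (4R)-2,6,6-trimethyl-4-[(triethylsilyl)oxy]cyclohex-1-en-1-yl trifluoromethanesulfonate + 5 but-3-en-2-one (methyl vinyl ketone)
Product: 7 (3E)-4-[(4R)-4-hydroxy-2,6,6-trimethylcyclohex-1-en-1-yl]but-3-en-2-one, via triethylsilyl ether 6 (not isolated)
Conditions: Pd(OAc)2 (5 mol %), PPh3 (10 mol %), Et3N, DMF, 70 °C; then 1 M HCl, THF, rt
Reagents that add atoms: none
Why: Heck coupling (oxidative addition of the alkenyl triflate to zerovalent palladium, insertion of the enone, syn β‑hydride elimination) gives the E‑dienone, and the acidic work‑up cleaves the labile silyl ether to give (3R)‑3‑hydroxy‑β‑ionone.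

**Step 4**
Reactants: 7 (3E)-4-[(4R)-4-hydroxy-2,6,6-trimethylcyclohex-1-en-1-yl]but-3-en-2-one
Product: 9 (3E)-4-[(1R,2S,4S)-1,2,4-trihydroxy-2,6,6-trimethylcyclohexyl]but-3-en-2-one, via osmate ester 8 (not isolated)
Conditions: OsO4 (1.05 equiv), TMEDA (1.1 equiv), CH2Cl2, −78 °C; then sat. aq. Na2SO3, THF, 45 °C
Reagents that add atoms: osmium tetroxide, O=[Os](=O)(=O)=O; N,N,N′,N′-tetramethylethylenediamine, CN(C)CCN(C)C (in 8 only)
Why: Suprafacial [3+2] cycloaddition of OsO4·TMEDA to the electron‑rich tetrasubstituted ring alkene forms the cyclic osmate ester on the face anti to the pseudoaxial gem‑dimethyl methyl and hydrogen‑bonded to the C3 hydroxyl, so both new C–O bonds are cis to each other and to the bought carbinol, setting C5 (S) and C6 (R).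

**Step 5**
Reactants: 9 (3E)-4-[(1R,2S,4S)-1,2,4-trihydroxy-2,6,6-trimethylcyclohexyl]but-3-en-2-one + 10 vinylmagnesium bromide
Product: 11 (1R,2S,4S)-1-[(1E)-3-hydroxy-3-methylpenta-1,4-dien-1-yl]-2,6,6-trimethylcyclohexane-1,2,4-triol (both epimers at the side-chain carbinol)
Conditions: CH2=CHMgBr (6 equiv), THF, −20 → 0 °C; then sat. aq. NH4Cl
Reagents that add atoms: none
Why: 1,2‑Grignard addition to the enone carbonyl after the excess reagent has deprotonated the three hydroxyls; the new carbinol centre forms unselectively but is erased in step 6.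

**Step 6**
Reactants: 11 (1R,2S,4S)-1-[(1E)-3-hydroxy-3-methylpenta-1,4-dien-1-yl]-2,6,6-trimethylcyclohexane-1,2,4-triol
Product: 12 {(2E,4E)-3-methyl-5-[(1R,2S,4S)-1,2,4-trihydroxy-2,6,6-trimethylcyclohexyl]penta-2,4-dien-1-yl}triphenylphosphonium bromide
Conditions: PPh3·HBr (1.05 equiv), MeOH, 0 °C → rt
Reagents that add atoms: triphenylphosphine hydrobromide, [Br-].c1ccc(cc1)[PH+](c1ccccc1)c1ccccc1
Why: SN1′ allylic transposition: the doubly allylic tertiary carbinol ionises to a pentadienyl cation that PPh3 captures at the primary terminus to give the conjugated E,E salt, while the ring C6 hydroxyl (its cation destabilised by the vicinal C5 hydroxyl) ionises much more slowly.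

**Step 7**
Reactants: 13 (3E)-4-[(1R)-2,6,6-trimethylcyclohex-2-en-1-yl]but-3-en-2-one [(R)-α-ionone] + 14 triethyl phosphonoacetate
Product: 15 ethyl (2E,4E)-3-methyl-5-[(1R)-2,6,6-trimethylcyclohex-2-en-1-yl]penta-2,4-dienoate
Conditions: NaH, THF, 0 °C → rt; chromatography (removes minor 2Z isomer)
Reagents that add atoms: none
Why: Horner–Wadsworth–Emmons olefination of the methyl ketone gives mainly the E trisubstituted enoate, and the hindered, weakly acidic allylic C6′–H stereocentre is retained.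

**Step 8**
Reactants: 15 ethyl (2E,4E)-3-methyl-5-[(1R)-2,6,6-trimethylcyclohex-2-en-1-yl]penta-2,4-dienoate
Product: 16 ethyl (2E,4E)-3-methyl-5-[(1R)-2,6,6-trimethyl-4-oxocyclohex-2-en-1-yl]penta-2,4-dienoate
Conditions: t-BuOOH (5 equiv), Rh2(cap)4 (1 mol %, cap = caprolactamate), K2CO3, CH2Cl2, rt
Reagents that add atoms: tert-butyl hydroperoxide, CC(C)(C)OO
Why: Radical allylic oxidation (hydrogen abstraction by tert‑butylperoxyl, then collapse of the mixed peroxide) converts the only secondary ring allylic CH2 into the enone; the tertiary C6′–H is shielded and lies near the alkene plane, so the stereocentre survives.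

**Step 9**
Reactants: 16 ethyl (2E,4E)-3-methyl-5-[(1R)-2,6,6-trimethyl-4-oxocyclohex-2-en-1-yl]penta-2,4-dienoate
Product: 18 (2E,4E)-5-[(1R,4R)-4-hydroxy-2,6,6-trimethylcyclohex-2-en-1-yl]-3-methylpenta-2,4-dien-1-ol, via hydroxy ester 17 (not isolated)
Conditions: LiBH(s-Bu)3 (1.2 equiv), THF, −78 °C; then i-Bu2AlH (3.5 equiv), −78 → 0 °C; aq. potassium sodium tartrate
Reagents that add atoms: none
Why: Substrate‑controlled 1,2‑hydride reduction: the bulky borohydride attacks the enone carbonyl equatorially, anti to the axial gem‑dimethyl methyl (the side chain sits pseudoaxial on the other face), giving the 3,6‑trans alcohol (3′R), and i‑Bu2AlH then reduces the dienoate to the primary allylic alcohol.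

**Step 10**
Reactants: 18 (2E,4E)-5-[(1R,4R)-4-hydroxy-2,6,6-trimethylcyclohex-2-en-1-yl]-3-methylpenta-2,4-dien-1-ol
Product: 19 {(2E,4E)-5-[(1R,4R)-4-hydroxy-2,6,6-trimethylcyclohex-2-en-1-yl]-3-methylpenta-2,4-dien-1-yl}triphenylphosphonium bromide
Conditions: PPh3·HBr (1.05 equiv), CH2Cl2/MeOH, 0 °C
Reagents that add atoms: triphenylphosphine hydrobromide, [Br-].c1ccc(cc1)[PH+](c1ccccc1)c1ccccc1
Why: SN1‑type substitution: the primary dienylic alcohol ionises (pentadienyl cation) much faster than the ring allylic alcohol and is captured by PPh3, so C3′ and C6′ are untouched.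

**Step 11**
Reactants: 19 {(2E,4E)-5-[(1R,4R)-4-hydroxy-2,6,6-trimethylcyclohex-2-en-1-yl]-3-methylpenta-2,4-dien-1-yl}triphenylphosphonium bromide + 20 (2E,4E,6E)-2,7-dimethylocta-2,4,6-trienedial
Product: 22 (2E,4E,6E,8E,10E,12E)-13-[(1R,4R)-4-hydroxy-2,6,6-trimethylcyclohex-2-en-1-yl]-2,7,11-trimethyltrideca-2,4,6,8,10,12-hexaenal, via phosphorus ylide 21 (not isolated)
Conditions: 20 (3 equiv), NaOMe (1.1 equiv, slow addition), CH2Cl2/MeOH, 0 °C → rt; then EtOH, reflux (Z → E)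
Reagents that add atoms: none
Why: Wittig olefination ([2+2] cycloaddition of ylide and aldehyde to an oxaphosphetane, then cycloreversion); the ylide is generated slowly in excess symmetrical dialdehyde so only one formyl group reacts, and heating equilibrates the new double bond to E.

**Step 12**
Reactants: 22 (2E,4E,6E,8E,10E,12E)-13-[(1R,4R)-4-hydroxy-2,6,6-trimethylcyclohex-2-en-1-yl]-2,7,11-trimethyltrideca-2,4,6,8,10,12-hexaenal + 12 {(2E,4E)-3-methyl-5-[(1R,2S,4S)-1,2,4-trihydroxy-2,6,6-trimethylcyclohexyl]penta-2,4-dien-1-yl}triphenylphosphonium bromide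
Product: 24 (3S,5S,6R,3′R,6′R)-5,6-dihydro-β,ε-carotene-3,5,6,3′-tetrol (5,6-dihydroxylutein), via phosphorus ylide 23 (not isolated)
Conditions: 12 (1.3 equiv), NaOMe (1.5 equiv), CH2Cl2/MeOH, 0 °C → rt; then EtOH, reflux (Z → E); crystallisation
Reagents that add atoms: none
Why: A second Wittig olefination ([2+2] cycloaddition to an oxaphosphetane and cycloreversion) joins C11 to C12 and completes the C40 polyene; the free hydroxyls tolerate methoxide, no stereocentre is touched, and heating gives the all‑E target.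

**Compound list**
1 | (4R,6R)-4-hydroxy-2,2,6-trimethylcyclohexan-1-one [(−)-actinol] | C[C@@H]1C[C@@H](O)CC(C)(C)C1=O | starting material
2 | (4R,6R)-2,2,6-trimethyl-4-[(triethylsilyl)oxy]cyclohexan-1-one | C[C@@H]1C[C@@H](O[Si](CC)(CC)CC)CC(C)(C)C1=O | intermediate
3 | lithium (4R)-2,6,6-trimethyl-4-[(triethylsilyl)oxy]cyclohex-1-en-1-olate | [Li+].CC1=C([O-])C(C)(C)C[C@H](O[Si](CC)(CC)CC)C1 | intermediate
4 | (4R)-2,6,6-trimethyl-4-[(triethylsilyl)oxy]cyclohex-1-en-1-yl trifluoromethanesulfonate | CC1=C(OS(=O)(=O)C(F)(F)F)C(C)(C)C[C@H](O[Si](CC)(CC)CC)C1 | intermediate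
5 | but-3-en-2-one (methyl vinyl ketone) | CC(=O)C=C | starting material
6 | (3E)-4-{(4R)-2,6,6-trimethyl-4-[(triethylsilyl)oxy]cyclohex-1-en-1-yl}but-3-en-2-one | CC1=C(/C=C/C(C)=O)C(C)(C)C[C@H](O[Si](CC)(CC)CC)C1 | intermediate
7 | (3E)-4-[(4R)-4-hydroxy-2,6,6-trimethylcyclohex-1-en-1-yl]but-3-en-2-one [(3R)-3-hydroxy-β-ionone] | CC1=C(/C=C/C(C)=O)C(C)(C)C[C@H](O)C1 | intermediate
8 | cyclic 5,6-osmate ester of 9 (dioxo-osmium glycolate, hexavalent osmium, TMEDA-bound) | CC(=O)/C=C/[C@]12O[Os-2]3(=O)(=O)(O[C@@]1(C)C[C@@H](O)CC2(C)C)[N+](C)(C)CC[N+]3(C)C | intermediate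
9 | (3E)-4-[(1R,2S,4S)-1,2,4-trihydroxy-2,6,6-trimethylcyclohexyl]but-3-en-2-one | CC(=O)/C=C/[C@@]1(O)C(C)(C)C[C@H](O)C[C@]1(C)O | intermediate
10 | vinylmagnesium bromide | C=C[Mg]Br | starting material
11 | (1R,2S,4S)-1-[(1E)-3-hydroxy-3-methylpenta-1,4-dien-1-yl]-2,6,6-trimethylcyclohexane-1,2,4-triol (side-chain carbinol epimers) | C=CC(C)(O)/C=C/[C@@]1(O)C(C)(C)C[C@H](O)C[C@]1(C)O | intermediate
12 | {(2E,4E)-3-methyl-5-[(1R,2S,4S)-1,2,4-trihydroxy-2,6,6-trimethylcyclohexyl]penta-2,4-dien-1-yl}triphenylphosphonium bromide | [Br-].c1ccccc1[P+](c1ccccc1)(c1ccccc1)C/C=C(C)/C=C/[C@@]1(O)C(C)(C)C[C@H](O)C[C@]1(C)O | intermediate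
13 | (3E)-4-[(1R)-2,6,6-trimethylcyclohex-2-en-1-yl]but-3-en-2-one [(R)-α-ionone] | CC1=CCCC(C)(C)[C@H]1/C=C/C(C)=O | starting material
14 | triethyl phosphonoacetate | CCOC(=O)CP(=O)(OCC)OCC | starting material
15 | ethyl (2E,4E)-3-methyl-5-[(1R)-2,6,6-trimethylcyclohex-2-en-1-yl]penta-2,4-dienoate | CC1=CCCC(C)(C)[C@H]1/C=C/C(C)=C/C(=O)OCC | intermediate
16 | ethyl (2E,4E)-3-methyl-5-[(1R)-2,6,6-trimethyl-4-oxocyclohex-2-en-1-yl]penta-2,4-dienoate | CC1=CC(=O)CC(C)(C)[C@H]1/C=C/C(C)=C/C(=O)OCC | intermediate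
17 | ethyl (2E,4E)-5-[(1R,4R)-4-hydroxy-2,6,6-trimethylcyclohex-2-en-1-yl]-3-methylpenta-2,4-dienoate | CC1=C[C@H](O)CC(C)(C)[C@H]1/C=C/C(C)=C/C(=O)OCC | intermediate
18 | (2E,4E)-5-[(1R,4R)-4-hydroxy-2,6,6-trimethylcyclohex-2-en-1-yl]-3-methylpenta-2,4-dien-1-ol | CC1=C[C@H](O)CC(C)(C)[C@H]1/C=C/C(C)=C/CO | intermediate
19 | {(2E,4E)-5-[(1R,4R)-4-hydroxy-2,6,6-trimethylcyclohex-2-en-1-yl]-3-methylpenta-2,4-dien-1-yl}triphenylphosphonium bromide | [Br-].CC1=C[C@H](O)CC(C)(C)[C@H]1/C=C/C(C)=C/C[P+](c1ccccc1)(c1ccccc1)c1ccccc1 | intermediate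
20 | (2E,4E,6E)-2,7-dimethylocta-2,4,6-trienedial | O=C/C(C)=C/C=C/C=C(C)/C=O | starting material
21 | phosphorus ylide of 19 | CC1=C[C@H](O)CC(C)(C)[C@H]1/C=C/C(C)=C/C=P(c1ccccc1)(c1ccccc1)c1ccccc1 | intermediate
22 | (2E,4E,6E,8E,10E,12E)-13-[(1R,4R)-4-hydroxy-2,6,6-trimethylcyclohex-2-en-1-yl]-2,7,11-trimethyltrideca-2,4,6,8,10,12-hexaenal | CC1=C[C@H](O)CC(C)(C)[C@H]1/C=C/C(C)=C/C=C/C(C)=C/C=C/C=C(C)/C=O | intermediate
23 | phosphorus ylide of 12 | c1ccccc1P(c1ccccc1)(c1ccccc1)=C/C=C(C)/C=C/[C@@]1(O)C(C)(C)C[C@H](O)C[C@]1(C)O | intermediate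
24 | (3S,5S,6R,3′R,6′R)-5,6-dihydro-β,ε-carotene-3,5,6,3′-tetrol (5,6-dihydroxylutein) | CC1=C[C@H](O)CC(C)(C)[C@H]1/C=C/C(C)=C/C=C/C(C)=C/C=C/C=C(C)/C=C/C=C(C)/C=C/[C@@]1(O)C(C)(C)C[C@H](O)C[C@]1(C)O | target

**Step count and risks**

Total: 12 steps (trihydroxy arm 6, ε arm 4, two couplings). Longest linear sequence: 7 steps (1 → 2 → 4 → 7 → 9 → 11 → 12 → 24).

Steps most likely to fail:

Step 4. OsO4 may also attack the enone C7=C8 bond, the facial ratio may be modest, and the hindered di‑tertiary osmate ester may hydrolyse slowly. The fallback sets out from 4 and comes back at 9. Sonogashira coupling of 4 with but-3-yn-2-ol (Pd(PPh3)2Cl2, CuI, Et3N) gives 4-{(4R)-2,6,6-trimethyl-4-[(triethylsilyl)oxy]cyclohex-1-en-1-yl}but-3-yn-2-ol F1. Dilute HCl then frees 4-[(4R)-4-hydroxy-2,6,6-trimethylcyclohex-1-en-1-yl]but-3-yn-2-ol F2, in which the ring alkene is the only C=C. The same OsO4·TMEDA cycloaddition gives (1S,2S,4S)-1-(3-hydroxybut-1-yn-1-yl)-2,6,6-trimethylcyclohexane-1,2,4-triol F3. trans‑Hydroalumination of the doubly propargylic alkyne with NaAlH2(OCH2CH2OMe)2 gives (1R,2S,4S)-1-[(1E)-3-hydroxybut-1-en-1-yl]-2,6,6-trimethylcyclohexane-1,2,4-triol F4. MnO2 oxidises only the allylic secondary alcohol and returns 9.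

Step 6. The tertiary allylic C6 hydroxyl next to the C5 carbinol can ionise under acid (pinacol‑type ring contraction or furanoid formation). The fallback sets out from 9 (and uses 22) and comes back at 24; it reverses the polarity of the last coupling so that the triol fragment never meets acid. HWE reaction of 9 with diethyl (cyanomethyl)phosphonate and NaH gives (2E,4E)-3-methyl-5-[(1R,2S,4S)-1,2,4-trihydroxy-2,6,6-trimethylcyclohexyl]penta-2,4-dienenitrile F5. i-Bu2AlH reduction and hydrolysis give (2E,4E)-3-methyl-5-[(1R,2S,4S)-1,2,4-trihydroxy-2,6,6-trimethylcyclohexyl]penta-2,4-dienal F6. In parallel, NaBH4 reduces 22 to (2E,4E,6E,8E,10E,12E)-13-[(1R,4R)-4-hydroxy-2,6,6-trimethylcyclohex-2-en-1-yl]-2,7,11-trimethyltrideca-2,4,6,8,10,12-hexaen-1-ol F7. PPh3·HBr converts it into {(2E,4E,6E,8E,10E,12E)-13-[(1R,4R)-4-hydroxy-2,6,6-trimethylcyclohex-2-en-1-yl]-2,7,11-trimethyltrideca-2,4,6,8,10,12-hexaen-1-yl}triphenylphosphonium bromide F8. Wittig reaction of F8 with F6 (NaOMe) gives 24.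

Step 8. Hydrogen abstraction at the doubly allylic C6′–H (loss of the stereocentre, over‑oxidation) or attack on the dienoate may compete. The fallback sets out from 13 and comes back at 19; it oxidises at the C13 stage with the chain carbonyl masked and reaches the salt through the vinyl carbinol. Ketalisation of 13 (ethylene glycol, TsOH) gives 2-methyl-2-{(E)-2-[(1R)-2,6,6-trimethylcyclohex-2-en-1-yl]ethenyl}-1,3-dioxolane F9. Allylic oxidation gives (4R)-3,5,5-trimethyl-4-[(E)-2-(2-methyl-1,3-dioxolan-2-yl)ethenyl]cyclohex-2-en-1-one F10. KBH(s-Bu)3 reduction gives (1R,4R)-3,5,5-trimethyl-4-[(E)-2-(2-methyl-1,3-dioxolan-2-yl)ethenyl]cyclohex-2-en-1-ol F11. Mild deketalisation (pyridinium tosylate, aqueous acetone) gives (3E)-4-[(1R,4R)-4-hydroxy-2,6,6-trimethylcyclohex-2-en-1-yl]but-3-en-2-one F12. CH2=CHMgBr gives (1R,4R)-4-[(1E)-3-hydroxy-3-methylpenta-1,4-dien-1-yl]-3,5,5-trimethylcyclohex-2-en-1-ol F13. PPh3·HBr converts this doubly allylic tertiary carbinol into 19.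

**Further compounds**
F1 | step 4 | 4-{(4R)-2,6,6-trimethyl-4-[(triethylsilyl)oxy]cyclohex-1-en-1-yl}but-3-yn-2-ol | CC1=C(C#CC(C)O)C(C)(C)C[C@H](O[Si](CC)(CC)CC)C1
F2 | step 4 | 4-[(4R)-4-hydroxy-2,6,6-trimethylcyclohex-1-en-1-yl]but-3-yn-2-ol | CC1=C(C#CC(C)O)C(C)(C)C[C@H](O)C1
F3 | step 4 | (1S,2S,4S)-1-(3-hydroxybut-1-yn-1-yl)-2,6,6-trimethylcyclohexane-1,2,4-triol | CC(O)C#C[C@@]1(O)C(C)(C)C[C@H](O)C[C@]1(C)O
F4 | step 4 | (1R,2S,4S)-1-[(1E)-3-hydroxybut-1-en-1-yl]-2,6,6-trimethylcyclohexane-1,2,4-triol | CC(O)/C=C/[C@@]1(O)C(C)(C)C[C@H](O)C[C@]1(C)O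
F5 | step 6 | (2E,4E)-3-methyl-5-[(1R,2S,4S)-1,2,4-trihydroxy-2,6,6-trimethylcyclohexyl]penta-2,4-dienenitrile | N#C/C=C(C)/C=C/[C@@]1(O)C(C)(C)C[C@H](O)C[C@]1(C)O
F6 | step 6 | (2E,4E)-3-methyl-5-[(1R,2S,4S)-1,2,4-trihydroxy-2,6,6-trimethylcyclohexyl]penta-2,4-dienal | O=C/C=C(C)/C=C/[C@@]1(O)C(C)(C)C[C@H](O)C[C@]1(C)O
F7 | step 6 | (2E,4E,6E,8E,10E,12E)-13-[(1R,4R)-4-hydroxy-2,6,6-trimethylcyclohex-2-en-1-yl]-2,7,11-trimethyltrideca-2,4,6,8,10,12-hexaen-1-ol | CC1=C[C@H](O)CC(C)(C)[C@H]1/C=C/C(C)=C/C=C/C(C)=C/C=C/C=C(C)/CO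
F8 | step 6 | {(2E,4E,6E,8E,10E,12E)-13-[(1R,4R)-4-hydroxy-2,6,6-trimethylcyclohex-2-en-1-yl]-2,7,11-trimethyltrideca-2,4,6,8,10,12-hexaen-1-yl}triphenylphosphonium bromide | [Br-].CC1=C[C@H](O)CC(C)(C)[C@H]1/C=C/C(C)=C/C=C/C(C)=C/C=C/C=C(C)/C[P+](c1ccccc1)(c1ccccc1)c1ccccc1
F9 | step 8 | 2-methyl-2-{(E)-2-[(1R)-2,6,6-trimethylcyclohex-2-en-1-yl]ethenyl}-1,3-dioxolane | CC1=CCCC(C)(C)[C@H]1/C=C/C1(C)OCCO1
F10 | step 8 | (4R)-3,5,5-trimethyl-4-[(E)-2-(2-methyl-1,3-dioxolan-2-yl)ethenyl]cyclohex-2-en-1-one | CC1=CC(=O)CC(C)(C)[C@H]1/C=C/C1(C)OCCO1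
F11 | step 8 | (1R,4R)-3,5,5-trimethyl-4-[(E)-2-(2-methyl-1,3-dioxolan-2-yl)ethenyl]cyclohex-2-en-1-ol | CC1=C[C@H](O)CC(C)(C)[C@H]1/C=C/C1(C)OCCO1
F12 | step 8 | (3E)-4-[(1R,4R)-4-hydroxy-2,6,6-trimethylcyclohex-2-en-1-yl]but-3-en-2-one | CC1=C[C@H](O)CC(C)(C)[C@H]1/C=C/C(C)=O
F13 | step 8 | (1R,4R)-4-[(1E)-3-hydroxy-3-methylpenta-1,4-dien-1-yl]-3,5,5-trimethylcyclohex-2-en-1-ol | CC1=C[C@H](O)CC(C)(C)[C@H]1/C=C/C(C)(O)C=C
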